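**Retrosynthetic overview**

1. Feature: in ring C, C2, C3 (bearing OMe) and C4 are a 2-methoxy-1,3-dicarbonyl unit held between ring B (on C2) and ring A (on C4); it is carried as a 3,5-diaryl-4-methoxyisoxazole in which the C3–C4 bond is already made.
2. Target ⇐ flavone-5,8-quinone (hydrogenation: quinone reduction and O-debenzylation) ⇐ 3,5,7,8-tetramethoxyflavone with a tribenzylated ring B (oxidative demethylation of the para-related C5/C8 pair).
3. Ring C ⇐ O1–C2 closure of the 2'-hydroxy diketone released from the isoxazole by N–O cleavage, hydrolysis and MOM removal; the MOM ether marks the oxygen that becomes O1.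
4. Isoxazole ⇐ [3+2] of the ring A nitrile oxide (future C4) with the pyrrolidine enamine of the ring B methoxymethyl ketone (future C2 and C3), forming the C3–C4 and C2–O bonds.
5. Nitrile oxide ⇐ 1,2,3,5-tetramethoxybenzene; enamine ⇐ tri-O-benzylgallic acid. Ring order: rings A and B are bought, the isoxazole ring is closed in step 9 and opened in step 10, ring C is closed in step 11.

Key step: step 9

Assumption: the geometry of the enamine is taken as (E), as expected from allylic strain; it is of no consequence, because both stereocentres of the cycloadduct are lost on aromatisation.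

**Step 1**
Reactants: 1 1,2,3,5-tetramethoxybenzene
Product: 2 2,3,4,6-tetramethoxybenzaldehyde
Conditions: POCl3, DMF, 0 °C to 60 °C; then aq. NaOAc
Reagents that add atoms: N,N-dimethylformamide CN(C)C=O (formyl carbon); water O (carbonyl oxygen)
Why: Vilsmeier–Haack formylation; the two free positions of this very electron-rich arene are equivalent, so a single monoaldehyde should form, and the formyl group then deactivates the ring towards a second substitution.

**Step 2**
Reactants: 2 2,3,4,6-tetramethoxybenzaldehyde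
Product: 3 2-hydroxy-3,4,6-trimethoxybenzaldehyde
Conditions: BCl3 (1.1 equiv), CH2Cl2, −78 °C to 0 °C; then H2O
Reagents that add atoms: none
Why: Chelation-directed Lewis acid demethylation of an ortho-methoxy aldehyde: BCl3 bound to the formyl oxygen should cleave the C2 methoxy group, which is pushed out of the ring plane by the C3 methoxy group and is therefore the more basic and more strained of the two ortho ethers, in line with the usual course of demethylation in 2,3,4,6-tetramethoxyaryl carbonyl compounds.

**Step 3**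
Reactants: 3 2-hydroxy-3,4,6-trimethoxybenzaldehyde
Product: 4 2-(methoxymethoxy)-3,4,6-trimethoxybenzaldehyde
Conditions: MOMCl, i-Pr2NEt, CH2Cl2, 0 °C to 40 °C
Reagents that add atoms: chloromethyl methyl ether COCCl
Why: O-alkylation of the phenol with MOMCl and a hindered amine base gives the acetal that later defines which oxygen becomes O1 and that should survive the neutral, basic and reductive steps up to step 11.

**Step 4**
Reactants: 4 2-(methoxymethoxy)-3,4,6-trimethoxybenzaldehyde
Product: 5 (E)-2-(methoxymethoxy)-3,4,6-trimethoxybenzaldehyde oxime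
Conditions: NH2OH·HCl, NaOAc, EtOH/H2O, rt to 50 °C
Reagents that add atoms: hydroxylamine hydrochloride Cl.NO
Why: Oxime condensation under acetate buffer, mild enough for the MOM acetal; the aldoxime should form as the (E)-isomer, with the hydroxyl group turned away from the doubly ortho-substituted ring.

**Step 5**
Reactants: 5 (E)-2-(methoxymethoxy)-3,4,6-trimethoxybenzaldehyde oxime
Product: 6 2-(methoxymethoxy)-3,4,6-trimethoxybenzonitrile oxide
Conditions: PhI(OAc)2 (1.1 equiv), MeOH, 0 °C; cold work-up, stored at −20 °C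
Reagents that add atoms: none
Why: Dehydrogenation of an aldoxime to a nitrile oxide with (diacetoxyiodo)benzene, a non-halogenating oxidant that should spare the free C5 position of the electron-rich ring; the two ortho substituents shield the dipole from dimerisation to the furoxan, so it should be isolable.

**Step 6**
Reactants: 7 3,4,5-tris(benzyloxy)benzoic acid
Product: 9 3,4,5-tris(benzyloxy)-N-methoxy-N-methylbenzamide, via acyl imidazole 8 (not isolated)
Conditions: CDI (1,1'-carbonyldiimidazole), THF, rt; then MeNH(OMe)·HCl, rt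
Reagents that add atoms: N,O-dimethylhydroxylamine hydrochloride CNOC.Cl
Why: Carboxyl activation as the acyl imidazole followed by aminolysis (Weinreb amide formation), with no acidic or reducing reagent that could touch the benzyl ethers.

**Step 7**
Reactants: 9 3,4,5-tris(benzyloxy)-N-methoxy-N-methylbenzamide
Product: 10 2-methoxy-1-[3,4,5-tris(benzyloxy)phenyl]ethan-1-one
Conditions: Bu3SnCH2OMe, n-BuLi, THF, −78 °C; then 9, −78 °C to −40 °C; aq. NH4Cl
Reagents that add atoms: tributyl(methoxymethyl)stannane CCCC[Sn](CCCC)(CCCC)COC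
Why: Weinreb ketone synthesis with (methoxymethyl)lithium made by tin–lithium exchange; the N-methoxy-N-methylamide takes up one equivalent of the organolithium only and releases the α-methoxy ketone at work-up, so no tertiary alcohol should form.

**Step 8**
Reactants: 10 2-methoxy-1-[3,4,5-tris(benzyloxy)phenyl]ethan-1-one; 11 pyrrolidine
Product: 12 (E)-1-{2-methoxy-1-[3,4,5-tris(benzyloxy)phenyl]ethenyl}pyrrolidine
Conditions: pyrrolidine (6 equiv), TiCl4 (0.6 equiv), toluene, 0 °C to rt; filtration under Ar, excess amine stripped in vacuo, used crude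
Reagents that add atoms: none
Why: TiCl4-mediated enamine condensation, in which the titanium reagent activates the conjugated aryl ketone and binds the water irreversibly; allylic strain with the pyrrolidine ring should place the methoxy group on the side of the aryl group.

**Step 9**
Reactants: 6 2-(methoxymethoxy)-3,4,6-trimethoxybenzonitrile oxide; 12 (E)-1-{2-methoxy-1-[3,4,5-tris(benzyloxy)phenyl]ethenyl}pyrrolidine
Product: 14 4-methoxy-3-[2-(methoxymethoxy)-3,4,6-trimethoxyphenyl]-5-[3,4,5-tris(benzyloxy)phenyl]isoxazole, via 5-pyrrolidinylisoxazoline adduct 13 (not isolated)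
Conditions: THF, 4 Å MS, 0 °C to rt; then AcOH, 40 °C
Reagents that add atoms: none
Why: This is a 1,3-dipolar cycloaddition of a nitrile oxide to an enamine, the standard enamine route to isoxazoles; it is concerted but asynchronous, and in the limit it is attack of the enamine β-carbon on the nitrile oxide carbon followed by 5-exo-trig closure of the oximate oxygen on the iminium carbon. It forms the future C3–C4 bond of the flavone and the C–O bond at the future C2 and closes the five-membered ring of 13; acetic acid then ionises the aminal carbon, and loss of pyrrolidine and of the C4 proton aromatises the ring to 14. The orientation needed, ring A on the carbon next to C–OMe and the oxide oxygen on the ring B carbon, is secured by the polarisation of the enamine, because the nitrogen lone pair makes the methoxy-bearing β-carbon the nucleophilic terminus and nitrogen is a far stronger donor than the ether oxygen. The two stereocentres of 13 arise by suprafacial addition to the (E)-enamine and are both erased on aromatisation, so no stereocontrol is required. Dimerisation of the dipole is held back by its two ortho substituents, and acid is added only after the dipole is consumed, so that liberated pyrrolidine cannot add to it.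

**Step 10**
Reactants: 14 4-methoxy-3-[2-(methoxymethoxy)-3,4,6-trimethoxyphenyl]-5-[3,4,5-tris(benzyloxy)phenyl]isoxazole
Product: 15 (2E)-3-amino-2-methoxy-3-[2-(methoxymethoxy)-3,4,6-trimethoxyphenyl]-1-[3,4,5-tris(benzyloxy)phenyl]prop-2-en-1-one
Conditions: Mo(CO)6 (1 equiv), MeCN/H2O, 80 °C
Reagents that add atoms: none
Why: Reductive cleavage of the isoxazole N–O bond by zerovalent molybdenum with water as the proton source should give the hydrogen-bonded vinylogous amide and, unlike catalytic hydrogenation, leave the benzyl ethers and the MOM acetal untouched.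

**Step 11**
Reactants: 15 (2E)-3-amino-2-methoxy-3-[2-(methoxymethoxy)-3,4,6-trimethoxyphenyl]-1-[3,4,5-tris(benzyloxy)phenyl]prop-2-en-1-one
Product: 17 3,5,7,8-tetramethoxy-2-[3,4,5-tris(benzyloxy)phenyl]-4H-chromen-4-one, via 2-methoxy-1,3-diketone phenol 16 (not isolated)
Conditions: 3 M aq. HCl, 1,4-dioxane, 70 °C
Reagents that add atoms: water O
Why: Acid hydrolysis of the vinylogous amide and of the MOM acetal should give diketone 16, whose freed C8a phenol can close only on the ring B carbonyl (6-exo-trig) and then dehydrates, the classical cyclodehydration of 2-hydroxydibenzoylmethanes to flavones.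

**Step 12**
Reactants: 17 3,5,7,8-tetramethoxy-2-[3,4,5-tris(benzyloxy)phenyl]-4H-chromen-4-one
Product: 18 3,7-dimethoxy-2-[3,4,5-tris(benzyloxy)phenyl]-4H-chromene-4,5,8-trione
Conditions: (NH4)2Ce(NO3)6 (2.5 equiv), MeCN/H2O, 0 °C
Reagents that add atoms: water O
Why: Oxidative demethylation of the para-related C5 and C8 methoxy groups by tetravalent cerium should give the 5,8-quinone, with the quinone oxygens coming from water, as in the classical oxidation of 5,7,8-trimethoxyflavones to flavone-5,8-quinones; the C7 methoxy group stays as a vinylogous ester, and ring B, which has no para-dialkoxy pair and is conjugated with the pyranone, should be oxidised more slowly.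

**Step 13**
Reactants: 18 3,7-dimethoxy-2-[3,4,5-tris(benzyloxy)phenyl]-4H-chromene-4,5,8-trione
Product: 19 5,8-dihydroxy-3,7-dimethoxy-2-(3,4,5-trihydroxyphenyl)-4H-chromen-4-one (5,8,3',4',5'-pentahydroxy-3,7-dimethoxyflavone)
Conditions: H2 (1 atm), 10% Pd/C, THF/MeOH, rt; filtration and concentration under Ar
Reagents that add atoms: none
Why: Catalytic hydrogenation should reduce the quinone to the 5,8-hydroquinone and hydrogenolyse the three benzyl ethers in one operation, while the tetrasubstituted C2=C3 bond of the vinylogous ester is not reduced under one atmosphere of hydrogen.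

**Compound list**

1 | 1,2,3,5-tetramethoxybenzene | COc1cc(OC)c(OC)c(OC)c1 | starting material
2 | 2,3,4,6-tetramethoxybenzaldehyde | O=Cc1c(OC)cc(OC)c(OC)c1OC | intermediate
3 | 2-hydroxy-3,4,6-trimethoxybenzaldehyde | O=Cc1c(OC)cc(OC)c(OC)c1O | intermediate
4 | 2-(methoxymethoxy)-3,4,6-trimethoxybenzaldehyde | O=Cc1c(OC)cc(OC)c(OC)c1OCOC | intermediate
5 | (E)-2-(methoxymethoxy)-3,4,6-trimethoxybenzaldehyde oxime | O/N=C/c1c(OC)cc(OC)c(OC)c1OCOC | intermediate
6 | 2-(methoxymethoxy)-3,4,6-trimethoxybenzonitrile oxide | [O-][N+]#Cc1c(OCOC)c(OC)c(OC)cc1OC | intermediate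
7 | 3,4,5-tris(benzyloxy)benzoic acid | OC(=O)c1cc(OCc2ccccc2)c(OCc2ccccc2)c(OCc2ccccc2)c1 | starting material
8 | 1-[3,4,5-tris(benzyloxy)benzoyl]-1H-imidazole | O=C(c1cc(OCc2ccccc2)c(OCc2ccccc2)c(OCc2ccccc2)c1)n1ccnc1 | intermediate (not isolated)
9 | 3,4,5-tris(benzyloxy)-N-methoxy-N-methylbenzamide | CON(C)C(=O)c1cc(OCc2ccccc2)c(OCc2ccccc2)c(OCc2ccccc2)c1 | intermediate
10 | 2-methoxy-1-[3,4,5-tris(benzyloxy)phenyl]ethan-1-one | COCC(=O)c1cc(OCc2ccccc2)c(OCc2ccccc2)c(OCc2ccccc2)c1 | intermediate
11 | pyrrolidine | C1CCNC1 | starting material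
12 | (E)-1-{2-methoxy-1-[3,4,5-tris(benzyloxy)phenyl]ethenyl}pyrrolidine | CO/C=C(/N1CCCC1)c1cc(OCc2ccccc2)c(OCc2ccccc2)c(OCc2ccccc2)c1 | intermediate
13 | rac-(4R,5R)-4-methoxy-3-[2-(methoxymethoxy)-3,4,6-trimethoxyphenyl]-5-(pyrrolidin-1-yl)-5-[3,4,5-tris(benzyloxy)phenyl]-4,5-dihydroisoxazole (4-OMe trans to pyrrolidinyl; racemic, one enantiomer drawn) | CO[C@@H]1C(c2c(OCOC)c(OC)c(OC)cc2OC)=NO[C@]1(N3CCCC3)c4cc(OCc5ccccc5)c(OCc6ccccc6)c(OCc7ccccc7)c4 | intermediate (not isolated)
14 | 4-methoxy-3-[2-(methoxymethoxy)-3,4,6-trimethoxyphenyl]-5-[3,4,5-tris(benzyloxy)phenyl]isoxazole | COc1c(-c2c(OCOC)c(OC)c(OC)cc2OC)noc1-c1cc(OCc2ccccc2)c(OCc2ccccc2)c(OCc2ccccc2)c1 | intermediate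
15 | (2E)-3-amino-2-methoxy-3-[2-(methoxymethoxy)-3,4,6-trimethoxyphenyl]-1-[3,4,5-tris(benzyloxy)phenyl]prop-2-en-1-one | CO/C(C(=O)c1cc(OCc2ccccc2)c(OCc2ccccc2)c(OCc2ccccc2)c1)=C(/N)c1c(OCOC)c(OC)c(OC)cc1OC | intermediate
16 | 1-(2-hydroxy-3,4,6-trimethoxyphenyl)-2-methoxy-3-[3,4,5-tris(benzyloxy)phenyl]propane-1,3-dione (racemic, enolisable) | COC(C(=O)c1c(O)c(OC)c(OC)cc1OC)C(=O)c1cc(OCc2ccccc2)c(OCc2ccccc2)c(OCc2ccccc2)c1 | intermediate (not isolated)
17 | 3,5,7,8-tetramethoxy-2-[3,4,5-tris(benzyloxy)phenyl]-4H-chromen-4-one | COc1cc(OC)c2c(=O)c(OC)c(-c3cc(OCc4ccccc4)c(OCc4ccccc4)c(OCc4ccccc4)c3)oc2c1OC | intermediate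
18 | 3,7-dimethoxy-2-[3,4,5-tris(benzyloxy)phenyl]-4H-chromene-4,5,8-trione | COC1=CC(=O)C2=C(OC(c3cc(OCc4ccccc4)c(OCc4ccccc4)c(OCc4ccccc4)c3)=C(OC)C2=O)C1=O | intermediate
19 | 5,8-dihydroxy-3,7-dimethoxy-2-(3,4,5-trihydroxyphenyl)-4H-chromen-4-one | COc1cc(O)c2c(=O)c(OC)c(-c3cc(O)c(O)c(O)c3)oc2c1O | target

**Step count**

Total step count: 13. Longest linear sequence: 10 steps (steps 1 to 5, then 9 to 13, from compound 1 to compound 19).

**Steps most likely to fail**

Step 9 (key step). The cycloaddition may be slow, because a doubly ortho-substituted, donor-rich dipole meets a trisubstituted enamine; meanwhile the nitrile oxide can isomerise to the aryl isocyanate and the enamine can hydrolyse. The fallback drops the isoxazole and builds the same dicarbonyl unit by aldol chemistry; it sets out from ketone 10 and aldehyde 4 and comes back to the route at flavone 17. The lithium enolate of 10 (LiN(i-Pr)2, THF, −78 °C) is added to 4 to give 3-hydroxy-2-methoxy-3-[2-(methoxymethoxy)-3,4,6-trimethoxyphenyl]-1-[3,4,5-tris(benzyloxy)phenyl]propan-1-one F1 as a mixture of diastereomers. Oxidation with Dess–Martin periodinane should give 2-methoxy-1-[2-(methoxymethoxy)-3,4,6-trimethoxyphenyl]-3-[3,4,5-tris(benzyloxy)phenyl]propane-1,3-dione F2. The acid conditions of step 11 then remove the MOM group and cyclodehydrate through 16 to 17.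

Step 12. Electron transfer from ring B or from its benzylic ethers to the cerium oxidant may compete with oxidation of ring A, leading to over-oxidation and loss of benzyl groups. The fallback changes the protection of ring B before the oxidation; it sets out from flavone 17 and comes back at target 19. Hydrogenolysis of 17 (H2, 10% Pd/C) gives 3,5,7,8-tetramethoxy-2-(3,4,5-trihydroxyphenyl)-4H-chromen-4-one F3. Acetylation (Ac2O, pyridine) gives 5-(3,5,7,8-tetramethoxy-4-oxo-4H-chromen-2-yl)benzene-1,2,3-triyl triacetate F4, whose ring B is now electron-poor. (NH4)2Ce(NO3)6 should then oxidise only ring A to 5-(3,7-dimethoxy-4,5,8-trioxo-5,8-dihydro-4H-chromen-2-yl)benzene-1,2,3-triyl triacetate F5. Reduction with Na2S2O4 gives 5-(5,8-dihydroxy-3,7-dimethoxy-4-oxo-4H-chromen-2-yl)benzene-1,2,3-triyl triacetate F6, and acid methanolysis (HCl, MeOH, under Ar) removes the acetates to give 19.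

Step 8. The condensation of the conjugated ketone may stay incomplete, TiCl4 may attack the benzyl ethers, or the enamine may hydrolyse back to the ketone during isolation. The fallback keeps the isoxazole but replaces the enamine by the enolate; it sets out from ketone 10 and nitrile oxide 6 and comes back at isoxazole 14. The lithium enolate of 10 (LiN(i-Pr)2, THF, −78 °C) should add through carbon to the nitrile oxide carbon of 6, and the oximate closes on the ketone to give, after quenching, 4-methoxy-3-[2-(methoxymethoxy)-3,4,6-trimethoxyphenyl]-5-[3,4,5-tris(benzyloxy)phenyl]-4,5-dihydroisoxazol-5-ol F7. Dehydration (cat. TsOH, toluene, 50 °C) aromatises it to 14.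

**Further compounds**

F1 | step 9 | 3-hydroxy-2-methoxy-3-[2-(methoxymethoxy)-3,4,6-trimethoxyphenyl]-1-[3,4,5-tris(benzyloxy)phenyl]propan-1-one (mixture of diastereomers) | COC(C(O)c1c(OCOC)c(OC)c(OC)cc1OC)C(=O)c1cc(OCc2ccccc2)c(OCc2ccccc2)c(OCc2ccccc2)c1
F2 | step 9 | 2-methoxy-1-[2-(methoxymethoxy)-3,4,6-trimethoxyphenyl]-3-[3,4,5-tris(benzyloxy)phenyl]propane-1,3-dione (racemic, enolisable) | COC(C(=O)c1c(OCOC)c(OC)c(OC)cc1OC)C(=O)c1cc(OCc2ccccc2)c(OCc2ccccc2)c(OCc2ccccc2)c1
F3 | step 12 | 3,5,7,8-tetramethoxy-2-(3,4,5-trihydroxyphenyl)-4H-chromen-4-one | COc1cc(OC)c2c(=O)c(OC)c(-c3cc(O)c(O)c(O)c3)oc2c1OC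
F4 | step 12 | 5-(3,5,7,8-tetramethoxy-4-oxo-4H-chromen-2-yl)benzene-1,2,3-triyl triacetate | COc1cc(OC)c2c(=O)c(OC)c(-c3cc(OC(C)=O)c(OC(C)=O)c(OC(C)=O)c3)oc2c1OC
F5 | step 12 | 5-(3,7-dimethoxy-4,5,8-trioxo-5,8-dihydro-4H-chromen-2-yl)benzene-1,2,3-triyl triacetate | COC1=CC(=O)C2=C(OC(c3cc(OC(C)=O)c(OC(C)=O)c(OC(C)=O)c3)=C(OC)C2=O)C1=O
F6 | step 12 | 5-(5,8-dihydroxy-3,7-dimethoxy-4-oxo-4H-chromen-2-yl)benzene-1,2,3-triyl triacetate | COc1cc(O)c2c(=O)c(OC)c(-c3cc(OC(C)=O)c(OC(C)=O)c(OC(C)=O)c3)oc2c1O
F7 | step 8 | 4-methoxy-3-[2-(methoxymethoxy)-3,4,6-trimethoxyphenyl]-5-[3,4,5-tris(benzyloxy)phenyl]-4,5-dihydroisoxazol-5-ol (mixture of diastereomers) | COC1C(c2c(OCOC)c(OC)c(OC)cc2OC)=NOC1(O)c1cc(OCc2ccccc2)c(OCc2ccccc2)c(OCc2ccccc2)c1
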